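**Assumption:** the target has no stereocentres (the prenyl alkene carries two identical methyls, so it has no E/Z isomer). "Single enantiomer" therefore does not apply, and the only geometric element is the E-enone of chalcone 3, which is consumed later.

## Retrosynthetic overview
- Target **1** (8-prenylkaempferol) comes from global MOM removal of flavonol **2**.
- **2** comes from Algar–Flynn–Oyamada (AFO) oxidative cyclisation of chalcone **3**. This forms the pyranone C-ring and the 3-OH together.
- **3** comes from Claisen–Schmidt condensation of acetophenone **4** with 4-hydroxybenzaldehyde **5** (B-ring).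
- **4** comes from regioselective bis-MOM protection of 3-prenylphloroacetophenone **6**, which leaves only the 2-OH next to the prenyl group free. This forces ring closure toward C-8 instead of C-6.
- **6** comes from C-prenylation of symmetrical phloroacetophenone **7** with prenyl bromide **8**; MOMCl is **9** and H2O2 is **10**. Ring order: A-ring prenylated first, then B-ring attached, then C-ring closed.

## Route

**Step 1**
Reactants: **7** 2,4,6-trihydroxyacetophenone (phloroacetophenone); **8** prenyl bromide
Product: **6** 1-(2,4,6-trihydroxy-3-(3-methylbut-2-en-1-yl)phenyl)ethan-1-one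
Conditions: KOH (3 equiv), H2O, 0 °C → rt, 4 h; chromatographic separation from bis-prenyl and O-prenyl by-products
Reagents that add atoms: prenyl bromide, CC(C)=CCBr
Why: the phloroglucinol phenoxide is C-alkylated by SN2 attack on the prenyl α-carbon. Because **7** is symmetrical, mono-C-alkylation gives only one regioisomer, with the prenyl group flanked by two OH groups. No stereocentre forms.

**Step 2**
Reactants: **6**; **9** chloromethyl methyl ether (MOMCl)
Product: **4** 1-(2-hydroxy-4,6-bis(methoxymethoxy)-3-(3-methylbut-2-en-1-yl)phenyl)ethan-1-one
Conditions: MOMCl (2.1 equiv), K2CO3, acetone, 0 °C → rt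
Reagents that add atoms: MOMCl, COCCl
Why: Williamson-type MOM etherification. The acidic 4-OH and the unhindered 6-OH react. The 2-OH is H-bonded to the C=O and flanked by the prenyl group, so it stays free. That single free 2-OH fixes the later cyclisation site. No stereocentre forms.

**Step 3**
Reactants: **4**; **5** 4-hydroxybenzaldehyde
Product: **3** (E)-1-(2-hydroxy-4,6-bis(methoxymethoxy)-3-prenylphenyl)-3-(4-hydroxyphenyl)prop-2-en-1-one
Conditions: 50% aq. KOH, EtOH, rt, 48 h
Reagents that add atoms: none
Why: Claisen–Schmidt aldol condensation; MOM ethers and the prenyl alkene are base-stable. Dehydration gives the thermodynamic E-enone.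

**Step 4**
Reactants: **3**; **10** hydrogen peroxide
Product: **2** 3,4'-dihydroxy-5,7-bis(methoxymethoxy)-8-prenylflavone
Conditions: 30% H2O2 (5 equiv), 4 M aq. NaOH, EtOH, 0 °C → rt, 16 h; then careful quench to pH ~5
Reagents that add atoms: hydrogen peroxide, OO (supplies the 3-OH oxygen)
Why: Algar–Flynn–Oyamada reaction. Nucleophilic (Weitz–Scheffer) epoxidation of the enone is followed by 6-endo opening by the only free phenol (2'-OH, which gives the 8-prenyl isomer). A second oxidation of the dihydroflavonol by excess H2O2/air gives the flavonol. The transient C2/C3 stereocentres are lost on aromatisation, so the product is achiral. The isolated prenyl alkene is not epoxidised by HOO⁻.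

**Step 5**
Reactant: **2**
Product: **1** 8-prenylkaempferol (3,5,7,4'-tetrahydroxy-8-(3-methylbut-2-en-1-yl)flavone)
Conditions: 2 M HCl, MeOH, 45 °C, 3 h
Reagents that add atoms: none (MOM leaves as CH2O and MeOH)
Why: acid hydrolysis of the two aryl MOM acetals. The flavonol and the prenyl group survive these mild conditions, and no stereocentre is involved.

## Compound list
1 | 8-prenylkaempferol | CC(C)=CCc1c(O)cc(O)c2c(=O)c(O)c(-c3ccc(O)cc3)oc12 | target
2 | 3,4'-dihydroxy-5,7-bis(MOM)-8-prenylflavone | CC(C)=CCc1c(OCOC)cc(OCOC)c2c(=O)c(O)c(-c3ccc(O)cc3)oc12 | intermediate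
3 | (E)-2'-hydroxy-4',6'-bis(MOM)-3'-prenyl-4-hydroxychalcone | CC(C)=CCc1c(OCOC)cc(OCOC)c(C(=O)/C=C/c2ccc(O)cc2)c1O | intermediate
4 | 2-hydroxy-4,6-bis(MOM)-3-prenylacetophenone | CC(=O)c1c(OCOC)cc(OCOC)c(CC=C(C)C)c1O | intermediate
5 | 4-hydroxybenzaldehyde | O=Cc1ccc(O)cc1 | starting material
6 | 3-prenyl-2,4,6-trihydroxyacetophenone | CC(=O)c1c(O)cc(O)c(CC=C(C)C)c1O | intermediate
7 | 2,4,6-trihydroxyacetophenone | CC(=O)c1c(O)cc(O)cc1O | starting material
8 | prenyl bromide (1-bromo-3-methylbut-2-ene) | CC(C)=CCBr | starting material (reagent)
9 | chloromethyl methyl ether (MOMCl) | COCCl | starting material (reagent)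
10 | hydrogen peroxide | OO | starting material (reagent)

## Totals
Total steps: 5. Longest linear sequence: 5 (7 → 6 → 4 → 3 → 2 → 1).

## Three steps most likely to fail
1. **Step 1 (mono-C-prenylation).** Yields are modest, and O-prenyl and 3,5-bis-prenyl products compete.
   - Fallback: reverse the order. Make the known symmetrical 2-hydroxy-4,6-bis(MOM)acetophenone first, then C3-prenylate its magnesium phenoxide (MeMgBr, prenyl bromide, THF). Protection then directs the alkylation instead of relying on aqueous C-alkylation.
2. **Step 2 (selective bis-MOM protection).** The 2-OH might be protected and the 6-OH left free, or a tri-MOM product might form. That would give a 6-prenyl flavonol after Step 4, or no cyclisation.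
   - Fallback: protect all three OH groups as MOM ethers. Then remove the 2-OMOM selectively by chelation-controlled cleavage next to the carbonyl (Me2BBr or MgBr2, low temperature). This is a global-protection and selective-deprotection approach.
3. **Step 4 (AFO).** The hindered 2'-OH and the 6'-alkoxy group can divert the reaction to aurone or dihydroflavonol, giving low flavonol yields.
   - Fallback: cyclise chalcone **3** to the flavanone (NaOAc, EtOH, reflux). Then hydroxylate C3 through the enolate (LiHMDS, Davis oxaziridine) and dehydrogenate the dihydroflavonol (I2 or DDQ). This avoids peroxide oxidation of the chalcone.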